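The readings are calculated with constants of no real substance; the scatter is artificial.

Product per litre at the end of the feed is the figure to carry between these runs, rather than the percent left, which you hoped would stay near noon's 50.2 %. You asked for a quick number, so here is the case.

| setting | spring | noon | flask |
|---|---|---|---|
| starting material | 0.20 M | 0.29 M | 0.39 M |
| partner | 0.78 M (fed, over 6.0 min) | 0.78 M (fed, over 6.0 min) | 0.780 M (fed, over 6.0 min) |
| free catalyst | 2 mM | 2 mM | 2.0 mM |
| remark | run made earlier; the fed solution adds 0.10 times the starting volume | run made earlier; the fed solution adds 0.10 times the starting volume | the fed solution adds 0.10 times the starting volume |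
| time |  |  | 12 min |

| run | time / min | starting material / % | product / % |
|---|---|---|---|
| spring | 2.00 | 86.8 | 12.9 |
| spring | 4.00 | 63.1 | 36.3 |
| spring | 6.00 | 37.8 | 61.9 |
| spring | 8.00 | 18.1 | 81.9 |
| spring | 10.0 | 7.0 | 92.8 |
| noon | 2.00 | 90.5 | 9.6 |
| noon | 4.00 | 72.9 | 27.9 |
| noon | 6.00 | 50.2 | 49.2 |
| noon | 8.00 | 32.9 | 67.9 |
| noon | 10.0 | 18.2 | 81.6 |

(each reading ± 0.5 percentage points)

- amount of starting material in percent of the starting material charged, at 2.5 min, 6.0 min and 12 min

Follow one molecule of starting material: its chance of being product when the feed ends is the product made per litre of starting volume over the charge. The noon run read 49.2 % of 0.29 M, which gives a product amount at the end of the feed of 0.143 M. The spring run gave 0.124 M. From spring to noon the charge grew by a factor of 1.45 but the amount grew by a factor of only 1.15, so between these two runs each molecule's chance fell, from 61.9 % to 49.2 %.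

For the flask, my own reckoning takes two cases. If the amount stays at the noon value, 63.4 % of the starting material is left at the end of the feed. If it keeps climbing in a straight line with the charge, 58.0 % is left. I would commit to the middle, 60.7 %, well above your hunch.

The forecast gives 89.8 %, 61.5 % and 22 %, slightly above my figure at the end of the feed, and among its grounds is that the rate is “nearly zero order in starting material”.

The flask gives 89.8 %, 61.0 % and 19.9 %, and the forecast stands within its margins.

    partner + free catalyst → catalyst intermediate A (k = 1.90 L mol⁻¹ s⁻¹)
    catalyst intermediate A ⇌ by-product + catalyst intermediate B (K = 17.0 M, k = 150 s⁻¹)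
    starting material + catalyst intermediate B ⇌ catalyst intermediate C (K = 0.870 L mol⁻¹, k = 62.0 L mol⁻¹ s⁻¹)
    catalyst intermediate C → catalyst intermediate D (k = 7.10 s⁻¹)
    catalyst intermediate D → free catalyst + product (k = 9.00 s⁻¹)
    partner ⇌ dormant form (K = 1.60, k = 0.0240 s⁻¹)

The flask held 0.152 M of product at 6.00 min, more than the carried 0.143 M. Laid on the spring charge, that carried amount gives 28.7 % left, where the spring run read 37.8 %. At 6.11 min in the flask, catalyst intermediate C falls back 10 times faster than it goes on, so a molecule of starting material bound there moves forward, on that visit, with a chance of 9.09 %. At 6.00 min the flask's catalyst stood 4.31 % as catalyst intermediate C and 66.7 % as free catalyst, its resting state at that moment.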